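**Retrosynthetic overview**
1. The target is released last from its fully protected form (three MOM ethers, one TES ether) by a single acid solvolysis.
2. Ring C is cut at C4a–C4 and C4–C3: carbon monoxide becomes C4 and is stitched between the iodinated C4a of ring A and the enol-ether beta carbon (future C3) of a (Z)-aryl styryl ether by carbonylative acyl-Heck closure. Ring C is the last ring formed.
3. Structural feature used: carbonyl carbon C4 is bonded only to C4a and C3. With C4 removed, ring A is a phenol (oxygen of C8a) with oxygens at C5 and C7 and the side chain at C6. A mirror plane through C8a and C6 makes C4a and C8 the same position, so iodination ortho to the phenol fixes the 6-alkyl pattern without any regiochemical choice.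
4. The (Z)-enol ether is made from the ring A 2-iodophenol and the ring B 6-ethynylchromene by base-mediated anti-Markovnikov hydrophenoxylation. Iodine is installed before the ether is formed, because lithiation of the assembled ether could not distinguish ring A from C8 of ring B and would endanger the base-sensitive Z enol ether.
5. Ring A comes from resorcinol (C2 lithiation and alkylation, then C5 C–H borylation and oxidation). Ring B comes from 5-bromo-2,4-dihydroxybenzaldehyde, its pyran ring being closed first of all by oxa-6π electrocyclisation.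

Key step: step 13

Assumption: 5-bromo-2,4-dihydroxybenzaldehyde is taken as a catalogue compound; the target has no stereocentre, so only the Z geometry of the enol ether has to be controlled.

**Route**

Step 1
Reactants: 1 resorcinol
Product: 2 1,3-bis(methoxymethoxy)benzene
Conditions: NaH (2.4 equiv), MOMCl (2.4 equiv), DMF, 0 °C to rt
Reagents that add atoms: chloromethyl methyl ether, COCCl
Why: Williamson-type O-alkylation of both sodium phenoxides by the reactive alpha-chloro ether should give the bis-acetal cleanly.

Step 2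
Reactants: 3 3-methylbutane-1,3-diol
Product: 4 4-iodo-2-methylbutan-2-ol
Conditions: PPh3, imidazole, I2, CH2Cl2, 0 °C to rt
Reagents that add atoms: iodine, II
Why: In the Appel iodination only the unhindered primary alcohol forms the alkoxyphosphonium ion that iodide displaces, so the tertiary alcohol should remain.

Step 3
Reactants: 4 4-iodo-2-methylbutan-2-ol
Product: 5 triethyl[(4-iodo-2-methylbutan-2-yl)oxy]silane
Conditions: TESOTf, 2,6-lutidine, CH2Cl2, −78 to 0 °C
Reagents that add atoms: triethylsilyl trifluoromethanesulfonate, CC[Si](CC)(CC)OS(=O)(=O)C(F)(F)F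
Why: A silyl triflate with a hindered pyridine base silylates tertiary alcohols and leaves the primary iodide untouched.

Step 4
Reactants: 2 1,3-bis(methoxymethoxy)benzene; 5 triethyl[(4-iodo-2-methylbutan-2-yl)oxy]silane
Product: 7 triethyl({4-[2,6-bis(methoxymethoxy)phenyl]-2-methylbutan-2-yl}oxy)silane, via aryllithium 6 (not isolated)
Conditions: n-BuLi (1.1 equiv), THF, 0 °C, 1 h; then 5 (1.2 equiv), 0 °C to rt
Reagents that add atoms: none
Why: Directed ortho-metalation takes place at C2 between the two chelating MOM ethers, and the aryllithium should then displace the primary iodide in an SN2 alkylation.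

Step 5
Reactants: 7 triethyl({4-[2,6-bis(methoxymethoxy)phenyl]-2-methylbutan-2-yl}oxy)silane
Product: 8 2-{3,5-bis(methoxymethoxy)-4-[3-methyl-3-(triethylsilyloxy)butyl]phenyl}-4,4,5,5-tetramethyl-1,3,2-dioxaborolane
Conditions: [Ir(OMe)(cod)]2 (1.5 mol%), 4,4'-di-tert-butyl-2,2'-bipyridine (3 mol%), B2pin2 (1.0 equiv), THF, 70 °C
Reagents that add atoms: bis(pinacolato)diboron, CC1(C)OB(B2OC(C)(C)C(C)(C)O2)OC1(C)C
Why: Iridium-catalysed aromatic C–H borylation is sterically controlled, and C5 (para to the chain) is the only ring CH without an ortho substituent.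

Step 6
Reactants: 8 2-{3,5-bis(methoxymethoxy)-4-[3-methyl-3-(triethylsilyloxy)butyl]phenyl}-4,4,5,5-tetramethyl-1,3,2-dioxaborolane
Product: 9 3,5-bis(methoxymethoxy)-4-[3-methyl-3-(triethylsilyloxy)butyl]phenol
Conditions: H2O2 (30% aq.), NaOH (aq.), THF, 0 °C
Reagents that add atoms: hydrogen peroxide, OO
Why: Oxidation of the arylboronate by hydroperoxide (1,2-aryl shift from boron to oxygen, then hydrolysis) gives the phenol under basic conditions that leave the acetals and the silyl ether intact.

Step 7
Reactants: 9 3,5-bis(methoxymethoxy)-4-[3-methyl-3-(triethylsilyloxy)butyl]phenol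
Product: 10 2-iodo-3,5-bis(methoxymethoxy)-4-[3-methyl-3-(triethylsilyloxy)butyl]phenol
Conditions: NIS (1.0 equiv), CH2Cl2, −20 to 0 °C, dark
Reagents that add atoms: N-iodosuccinimide, O=C1CCC(=O)N1I
Why: Electrophilic aromatic iodination of the very electron-rich phenol can only occur at the two free ring carbons, which are mirror-related, so one equivalent of reagent should give a single monoiodide.

Step 8
Reactants: 11 5-bromo-2,4-dihydroxybenzaldehyde
Product: 12 5-bromo-2-hydroxy-4-(methoxymethoxy)benzaldehyde
Conditions: MOMCl (1.1 equiv), K2CO3, acetone, 0 °C to rt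
Reagents that add atoms: chloromethyl methyl ether, COCCl
Why: The 2-hydroxyl is hydrogen-bonded to the aldehyde, so O-alkylation should take place selectively at the more acidic, free 4-hydroxyl.

Step 9
Reactants: 12 5-bromo-2-hydroxy-4-(methoxymethoxy)benzaldehyde
Product: 14 6-bromo-7-(methoxymethoxy)-2,2-dimethyl-2H-chromene, via allylic carbinol 13 (not isolated)
Conditions: 2-methylprop-1-enylmagnesium bromide (2.5 equiv), THF, −20 to 0 °C; aq. NH4Cl; crude carbinol, PPTS (5 mol%), toluene, 50 °C
Reagents that add atoms: 2-methylprop-1-enylmagnesium bromide, CC(C)=C[Mg]Br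
Why: Grignard 1,2-addition (the first equivalent only deprotonates the phenol) gives the racemic ortho-hydroxybenzylic allylic carbinol, whose stereocentre is lost when mild acid dehydrates it to an ortho-quinone methide that closes by oxa-6π electrocyclisation to the 2,2-dimethylchromene.

Step 10
Reactants: 14 6-bromo-7-(methoxymethoxy)-2,2-dimethyl-2H-chromene
Product: 15 {[7-(methoxymethoxy)-2,2-dimethyl-2H-chromen-6-yl]ethynyl}trimethylsilane
Conditions: ethynyltrimethylsilane (1.5 equiv), PdCl2(PhCN)2 (3 mol%), [HP(t-Bu)3]BF4 (6 mol%), CuI (2 mol%), i-Pr2NH, 1,4-dioxane, 40 °C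
Reagents that add atoms: ethynyltrimethylsilane, C#C[Si](C)(C)C
Why: Sonogashira coupling with a bulky electron-rich trialkylphosphine is suited to electron-rich ortho-alkoxy aryl bromides and should leave the cis-disubstituted chromene alkene alone.

Step 11
Reactants: 15 {[7-(methoxymethoxy)-2,2-dimethyl-2H-chromen-6-yl]ethynyl}trimethylsilane
Product: 16 6-ethynyl-7-(methoxymethoxy)-2,2-dimethyl-2H-chromene
Conditions: K2CO3 (cat.), MeOH–THF, rt
Reagents that add atoms: none
Why: Base-catalysed methanolysis cleaves the alkynyl C–Si bond and does not touch the acetal or the chromene.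

Step 12
Reactants: 10 2-iodo-3,5-bis(methoxymethoxy)-4-[3-methyl-3-(triethylsilyloxy)butyl]phenol; 16 6-ethynyl-7-(methoxymethoxy)-2,2-dimethyl-2H-chromene
Product: 17 (Z)-6-(2-{2-iodo-3,5-bis(methoxymethoxy)-4-[3-methyl-3-(triethylsilyloxy)butyl]phenoxy}vinyl)-7-(methoxymethoxy)-2,2-dimethyl-2H-chromene
Conditions: 10 (1.1 equiv), Cs2CO3 (0.5 equiv), NMP, 100 °C, argon, dark, stopped before Z to E equilibration
Reagents that add atoms: none
Why: Base-mediated anti-Markovnikov hydrophenoxylation of an arylacetylene is a nucleophilic trans-addition (phenoxide attacks the terminal carbon and the vinyl anion is protonated anti to it), which should give the Z enol ether as the kinetic product while the aryl iodide, inert without a transition metal, survives.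

Step 13
Reactants: 17 (Z)-6-(2-{2-iodo-3,5-bis(methoxymethoxy)-4-[3-methyl-3-(triethylsilyloxy)butyl]phenoxy}vinyl)-7-(methoxymethoxy)-2,2-dimethyl-2H-chromene; 18 carbon monoxide
Product: 19 3-[7-(methoxymethoxy)-2,2-dimethyl-2H-chromen-6-yl]-5,7-bis(methoxymethoxy)-6-[3-methyl-3-(triethylsilyloxy)butyl]-4H-chromen-4-one
Conditions: Pd(OAc)2 (5 mol%), 1,3-bis(diphenylphosphino)propane (6 mol%), Et3N (3 equiv), CO (10 bar), 1,4-dioxane, 100 °C
Reagents that add atoms: none
Why: Proposed new method: zerovalent palladium (formed from Pd(OAc)2 and the bisphosphine) should add oxidatively to the C4a–I bond of 17, and CO should insert quickly into the doubly ortho-substituted aryl–palladium bond to give an aroylpalladium iodide held next to the enol ether. The aroyl carbon is then expected to bond to the enol-ether beta carbon (future C3) while palladium goes to the oxygen-bearing carbon (future C2), a 6-endo-trig cyclic acylpalladation that forms C4a–C4 and C4–C3 and closes ring C; loss of the C3 hydrogen with palladium (syn beta-hydride elimination, or base-assisted elimination because this hydrogen is alpha to the new ketone) gives the C2=C3 bond, and Et3N returns zerovalent palladium. The closest known reaction types are cyclic acylpalladation of alkenes (intramolecular carbonylative Heck reaction), intermolecular carbonylative Heck acylation of vinyl ethers at their beta carbon, and carbonylative closure of N-(2-haloaryl)enamines to 4-quinolones; closure of an aryl (Z)-styryl ether to a chromone ring is not established. No stereocentre is formed. The step needs 6-endo acylation at C3 to win over 5-exo acylation at C2 (which would lead to an aurone) and over CO-free 5-endo arylation (a 3-arylbenzofuran): the oxygen lone pair makes C3 the nucleophilic carbon and stabilises charge at C2, the cis aryloxy group and the ortho OMOM group twist ring B out of conjugation so that benzylic stabilisation of the 5-exo adduct is weak, and 10 bar of CO with a chelating bisphosphine should keep the arylpalladium stage short. The Z geometry places the C3 hydrogen cis to palladium in the 2-palladated chroman-4-one adduct, and the neutral amine medium should leave the chromene, the three MOM acetals and the TES ether untouched.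

Step 14
Reactants: 19 3-[7-(methoxymethoxy)-2,2-dimethyl-2H-chromen-6-yl]-5,7-bis(methoxymethoxy)-6-[3-methyl-3-(triethylsilyloxy)butyl]-4H-chromen-4-one
Product: 20 5,7-dihydroxy-6-(3-hydroxy-3-methylbutyl)-3-(7-hydroxy-2,2-dimethyl-2H-chromen-6-yl)-4H-chromen-4-one
Conditions: HCl (2 M aq.), MeOH–THF, 40 °C
Reagents that add atoms: none
Why: Acid-catalysed acetal exchange with methanol removes the three MOM groups and the same medium solvolyses the tertiary TES ether, under dilute conditions meant to spare the chromene alkene and the tertiary alcohol.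

**Compound list**
1 | resorcinol (benzene-1,3-diol) | Oc1cccc(O)c1 | starting material
2 | 1,3-bis(methoxymethoxy)benzene | COCOc1cccc(OCOC)c1 | intermediate
3 | 3-methylbutane-1,3-diol | CC(C)(O)CCO | starting material
4 | 4-iodo-2-methylbutan-2-ol | CC(C)(O)CCI | intermediate
5 | triethyl[(4-iodo-2-methylbutan-2-yl)oxy]silane | CC[Si](CC)(CC)OC(C)(C)CCI | intermediate
6 | [2,6-bis(methoxymethoxy)phenyl]lithium | [Li]c1c(OCOC)cccc1OCOC | intermediate
7 | triethyl({4-[2,6-bis(methoxymethoxy)phenyl]-2-methylbutan-2-yl}oxy)silane | CC[Si](CC)(CC)OC(C)(C)CCc1c(OCOC)cccc1OCOC | intermediate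
8 | 2-{3,5-bis(methoxymethoxy)-4-[3-methyl-3-(triethylsilyloxy)butyl]phenyl}-4,4,5,5-tetramethyl-1,3,2-dioxaborolane | CC[Si](CC)(CC)OC(C)(C)CCc1c(OCOC)cc(cc1OCOC)B1OC(C)(C)C(C)(C)O1 | intermediate
9 | 3,5-bis(methoxymethoxy)-4-[3-methyl-3-(triethylsilyloxy)butyl]phenol | CC[Si](CC)(CC)OC(C)(C)CCc1c(OCOC)cc(O)cc1OCOC | intermediate
10 | 2-iodo-3,5-bis(methoxymethoxy)-4-[3-methyl-3-(triethylsilyloxy)butyl]phenol | CC[Si](CC)(CC)OC(C)(C)CCc1c(OCOC)cc(O)c(I)c1OCOC | intermediate
11 | 5-bromo-2,4-dihydroxybenzaldehyde | O=Cc1cc(Br)c(O)cc1O | starting material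
12 | 5-bromo-2-hydroxy-4-(methoxymethoxy)benzaldehyde | COCOc1cc(O)c(C=O)cc1Br | intermediate
13 | 1-[5-bromo-2-hydroxy-4-(methoxymethoxy)phenyl]-3-methylbut-2-en-1-ol (racemic) | COCOc1cc(O)c(C(O)C=C(C)C)cc1Br | intermediate
14 | 6-bromo-7-(methoxymethoxy)-2,2-dimethyl-2H-chromene | COCOc1cc2OC(C)(C)C=Cc2cc1Br | intermediate
15 | {[7-(methoxymethoxy)-2,2-dimethyl-2H-chromen-6-yl]ethynyl}trimethylsilane | COCOc1cc2OC(C)(C)C=Cc2cc1C#C[Si](C)(C)C | intermediate
16 | 6-ethynyl-7-(methoxymethoxy)-2,2-dimethyl-2H-chromene | COCOc1cc2OC(C)(C)C=Cc2cc1C#C | intermediate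
17 | (Z)-6-(2-{2-iodo-3,5-bis(methoxymethoxy)-4-[3-methyl-3-(triethylsilyloxy)butyl]phenoxy}vinyl)-7-(methoxymethoxy)-2,2-dimethyl-2H-chromene | CC(C)(CCc1c(OCOC)cc(O/C=C\c2cc3c(cc2OCOC)OC(C)(C)C=C3)c(I)c1OCOC)O[Si](CC)(CC)CC | intermediate
18 | carbon monoxide | [C-]#[O+] | starting material
19 | 3-[7-(methoxymethoxy)-2,2-dimethyl-2H-chromen-6-yl]-5,7-bis(methoxymethoxy)-6-[3-methyl-3-(triethylsilyloxy)butyl]-4H-chromen-4-one | CC(C)(CCc1c(OCOC)cc2occ(-c3cc4c(cc3OCOC)OC(C)(C)C=C4)c(=O)c2c1OCOC)O[Si](CC)(CC)CC | intermediate
20 | 5,7-dihydroxy-6-(3-hydroxy-3-methylbutyl)-3-(7-hydroxy-2,2-dimethyl-2H-chromen-6-yl)-4H-chromen-4-one | CC(C)(O)CCc1c(O)cc2occ(-c3cc4c(cc3O)OC(C)(C)C=C4)c(=O)c2c1O | target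

**Step count**
Total step count: 14.
Longest linear sequence: 9 steps (steps 2, 3, 4, 5, 6, 7, 12, 13, 14, from 3-methylbutane-1,3-diol).

**Steps most likely to fail**

1. Step 13 (proposed new method). The aroylpalladium may add 5-exo to the oxygen-bearing carbon and go on to an aurone, or the arylpalladium may cyclise before CO inserts and give a 3-arylbenzofuran. The fallback uses established isoflavone chemistry, sets out from iodophenol 10 and bromochromene 14, and returns at 19. Stille coupling of 10 with tributyl(1-ethoxyvinyl)stannane (Pd(PPh3)4, toluene, 90 °C) should give the 1-ethoxyvinyl arene F1. Brief hydrolysis with aqueous oxalic acid should give the 2-hydroxyacetophenone F2. Condensation with N,N-dimethylformamide dimethyl acetal should give the enaminone F3, and iodine-induced cyclisation (I2, pyridine, CHCl3) the 3-iodochromone F4. In parallel, Miyaura borylation of 14 (B2pin2, PdCl2(dppf), KOAc, dioxane, 80 °C) should give the chromenyl boronate F5. Suzuki–Miyaura coupling of F4 with F5 (PdCl2(dppf), K3PO4, dioxane–water) then forms the C3–aryl bond and delivers 19.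

2. Step 12. The hindered phenoxide may add only slowly to the electron-rich alkyne, and at the temperature then needed the Z enol ether may equilibrate to the E isomer. The fallback replaces nucleophilic addition by stereoretentive cross-coupling, sets out from bromochromene 14 and iodophenol 10, and returns at 17. Bromine–lithium exchange on 14 (n-BuLi, THF, −78 °C) and formylation with DMF should give the chromene-6-carbaldehyde F6. Stork–Zhao olefination (iodomethyltriphenylphosphonium iodide, NaN(SiMe3)2, THF–DMPU, −78 °C) should give the (Z)-vinyl iodide F7. Copper-catalysed O-vinylation of 10 with F7 (CuI, N,N-dimethylglycine, Cs2CO3, dioxane, 60 °C) proceeds with retention of alkene geometry and should give 17; the doubly ortho-flanked aryl iodide of 10 is expected to be much slower than the vinyl iodide.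

3. Step 14. Under Brønsted acid the tertiary alcohol may ionise and cyclise onto the C5 or C7 hydroxyl, or the chromene C3=C4 bond of ring B may be protonated and add methanol, before the last MOM group has left. The fallback unmasks in two non-protic stages, sets out from 19, and returns at 20. Bu4NF (THF, 0 °C) should remove the silyl group to give the tertiary alcohol tris-MOM ether F8. ZnBr2 with propane-1-thiol (CH2Cl2, 0 °C) should then transfer the three methoxymethyl groups to sulfur within minutes and give 20.

**Further compounds**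
F1 | step 13 | 2-(1-ethoxyvinyl)-3,5-bis(methoxymethoxy)-4-[3-methyl-3-(triethylsilyloxy)butyl]phenol | CCOC(=C)c1c(O)cc(OCOC)c(CCC(C)(C)O[Si](CC)(CC)CC)c1OCOC
F2 | step 13 | 1-{6-hydroxy-2,4-bis(methoxymethoxy)-3-[3-methyl-3-(triethylsilyloxy)butyl]phenyl}ethan-1-one | CC(=O)c1c(O)cc(OCOC)c(CCC(C)(C)O[Si](CC)(CC)CC)c1OCOC
F3 | step 13 | (E)-3-(dimethylamino)-1-{6-hydroxy-2,4-bis(methoxymethoxy)-3-[3-methyl-3-(triethylsilyloxy)butyl]phenyl}prop-2-en-1-one | CN(C)/C=C/C(=O)c1c(O)cc(OCOC)c(CCC(C)(C)O[Si](CC)(CC)CC)c1OCOC
F4 | step 13 | 3-iodo-5,7-bis(methoxymethoxy)-6-[3-methyl-3-(triethylsilyloxy)butyl]-4H-chromen-4-one | CC[Si](CC)(CC)OC(C)(C)CCc1c(OCOC)cc2occ(I)c(=O)c2c1OCOC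
F5 | step 13 | 2-[7-(methoxymethoxy)-2,2-dimethyl-2H-chromen-6-yl]-4,4,5,5-tetramethyl-1,3,2-dioxaborolane | COCOc1cc2OC(C)(C)C=Cc2cc1B1OC(C)(C)C(C)(C)O1
F6 | step 12 | 7-(methoxymethoxy)-2,2-dimethyl-2H-chromene-6-carbaldehyde | COCOc1cc2OC(C)(C)C=Cc2cc1C=O
F7 | step 12 | (Z)-6-(2-iodovinyl)-7-(methoxymethoxy)-2,2-dimethyl-2H-chromene | COCOc1cc2OC(C)(C)C=Cc2cc1/C=C\I
F8 | step 14 | 6-(3-hydroxy-3-methylbutyl)-3-[7-(methoxymethoxy)-2,2-dimethyl-2H-chromen-6-yl]-5,7-bis(methoxymethoxy)-4H-chromen-4-one | CC(C)(O)CCc1c(OCOC)cc2occ(-c3cc4c(cc3OCOC)OC(C)(C)C=C4)c(=O)c2c1OCOC
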